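**Retrosynthetic overview**
1. C13–C14 is cut last: the 14-membered ring comes from a new nickel-catalysed reductive acyl–allyl macrocyclisation of a 2-pyridyl thioester onto an (E)-allylic pivalate.
2. C10–C11 is cut next: a B-alkyl Suzuki coupling joins the C8 vinyl group to an (E)-iodoalkene pivalate (fragment B: C11–C13, C20).
3. The γ-lactone (C1, C14–C17) comes from a chelation-controlled indium allylation of a C2 α-hydroxy aldehyde with a (Z)-allylic bromide (fragment A), lactonisation, then conjugate reduction and equilibration at C15.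
4. The oxolane comes from Sharpless epoxidation of a (Z)-allylic alcohol and 5-exo epoxide opening by the C7 hydroxyl; C7/C8 come from a Brown (Z)-crotylation of a neryl acetate-derived aldehyde.
5. Ring order: oxolane (step 8), γ-lactone (step 10), 14-membered carbocycle (step 17).

Assumption: cembrane-type locants are used throughout (C1 lactone CH next to the ketone, C2 lactone CH–O, C3 carbinol, C4 and C7 oxolane carbons, C8 CH(CH3), C11=C12, C13 CH2, C14 ketone, C15 lactone CH(CH3), C16 lactone C=O); with them the target is (1R,2S,3R,4R,7R,8R,15R,11E). Compounds 1, 2, 5, 9, (−)-Ipc2BOMe and D-(−)-diethyl tartrate are bought.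

**Fragment A**

Step 1
Reactants: 1 methyl acrylate; 2 (tert-butyldimethylsilyloxy)acetaldehyde
Product: 3 methyl 2-[2-(tert-butyldimethylsilyloxy)-1-hydroxyethyl]prop-2-enoate (racemic)
Conditions: DABCO (0.3 equiv), MeOH, rt, 3 d
Reagents that add atoms: none
Why: Morita–Baylis–Hillman reaction, in which the DABCO–acrylate zwitterion adds to the reactive α-silyloxy aldehyde; the racemic carbinol centre is removed in step 2.

Step 2
Reactants: 3 methyl 2-[2-(tert-butyldimethylsilyloxy)-1-hydroxyethyl]prop-2-enoate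
Product: 4 methyl (2Z)-2-(bromomethyl)-4-(tert-butyldimethylsilyloxy)but-2-enoate
Conditions: NBS, Me2S, CH2Cl2, 0 °C → rt
Reagents that add atoms: N-bromosuccinimide, O=C1CCC(=O)N1Br
Why: The sulfonium reagent from NBS and Me2S activates the hydroxyl and bromide attacks in the SN2' sense (allylic transposition), giving the trisubstituted (2Z)-2-(bromomethyl)enoate with the ester trans to the CH2OTBS group.

**Fragment B**

Step 3
Reactants: 5 prop-2-yn-1-ol
Product: 7 (2E)-3-iodo-2-methylprop-2-en-1-ol, via alkenylalane 6 (not isolated)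
Conditions: AlMe3 (3 equiv), Cp2ZrCl2 (25 mol %), CH2Cl2, 0 °C → rt; then I2, THF, −30 → 0 °C
Reagents that add atoms: trimethylaluminium, C[Al](C)C; iodine, II
Why: Negishi zirconium-catalysed carboalumination adds CH3 and Al syn across the alkyne with Al on the terminal carbon, and iodinolysis with retention gives only the E iodoalkene.

Step 4
Reactants: 7 (2E)-3-iodo-2-methylprop-2-en-1-ol
Product: 8 (2E)-3-iodo-2-methylprop-2-en-1-yl pivalate
Conditions: PivCl, pyridine, DMAP (cat.), CH2Cl2, 0 °C → rt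
Reagents that add atoms: pivaloyl chloride, CC(C)(C)C(=O)Cl
Why: Standard acylation; the pivalate survives the later aqueous base, fluoride and oxidation steps and serves as the allylic leaving group in step 17.

**Main line**

Step 5
Reactants: 9 neryl acetate
Product: 10 (2Z)-5-(3,3-dimethyloxiran-2-yl)-3-methylpent-2-en-1-yl acetate (racemic epoxide)
Conditions: mCPBA (1.05 equiv), CH2Cl2, −10 → 0 °C
Reagents that add atoms: 3-chloroperbenzoic acid, OOC(=O)c1cccc(Cl)c1
Why: Prilezhaev epoxidation is selective for the electron-rich remote 6,7-alkene over the 2,3-alkene deactivated by the allylic acetate; the new centre is cut out in step 6.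

Step 6
Reactants: 10 (2Z)-5-(3,3-dimethyloxiran-2-yl)-3-methylpent-2-en-1-yl acetate
Product: 11 (2Z)-3-methyl-6-oxohex-2-en-1-yl acetate
Conditions: HIO4·2H2O, THF/Et2O, 0 °C
Reagents that add atoms: none
Why: Periodic acid hydrates the epoxide at the tertiary carbon and cleaves the glycol (Malaprade cleavage) to the aldehyde, whose oxygen is the former epoxide oxygen, leaving the Z-alkene and acetate untouched.

Step 7
Reactants: 11 (2Z)-3-methyl-6-oxohex-2-en-1-yl acetate
Product: 13 (2Z,6R,7R)-3,7-dimethylnona-2,8-diene-1,6-diol, via borinate ester 12 (not isolated)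
Conditions: cis-2-butene, n-BuLi, KOt-Bu, THF, −78 → −45 °C; (−)-Ipc2BOMe, −78 °C; BF3·OEt2; 11, −78 °C, 4 h; then 3 M NaOH, 30% H2O2, rt → 50 °C
Reagents that add atoms: (Z)-crotyldiisopinocampheylborane, C/C=C\CB([C@@H]1C[C@@H]2C[C@H]([C@H]1C)C2(C)C)[C@@H]1C[C@@H]2C[C@H]([C@H]1C)C2(C)C, made in the flask from cis-2-butene, C/C=C\C
Why: Brown asymmetric crotylboration through a closed chair (Zimmerman–Traxler) transition state, where the Z-crotyl geometry gives the syn C7-OH/C8-CH3 pair and the isopinocampheyl groups from (+)-α-pinene direct attack to the Si face, setting C7 (R) and C8 (R); the alkaline peroxide work-up oxidises the borinate and saponifies the acetate.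

Step 8
Reactants: 13 (2Z,6R,7R)-3,7-dimethylnona-2,8-diene-1,6-diol
Product: 15 (1R)-1-[(2R,5R)-5-[(2R)-but-3-en-2-yl]-2-methyloxolan-2-yl]ethane-1,2-diol, via epoxy alcohol 14 (not isolated)
Conditions: Ti(OiPr)4 (10 mol %), D-(−)-diethyl tartrate (12 mol %), t-BuOOH, 4 Å MS, CH2Cl2, −20 °C; then CSA (10 mol %), 0 °C → rt
Reagents that add atoms: tert-butyl hydroperoxide, CC(C)(C)OO
Why: Sharpless asymmetric epoxidation of the (Z)-allylic alcohol with D-(−)-tartrate gives the (2R,3S)-epoxy alcohol by reagent control, and acid-promoted 5-exo opening by the C7 hydroxyl at the tertiary carbon with inversion sets C4 (R), leaves C3 (R) as the carbinol and closes the 2,5-trans oxolane.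

Step 9
Reactants: 15 (1R)-1-[(2R,5R)-5-[(2R)-but-3-en-2-yl]-2-methyloxolan-2-yl]ethane-1,2-diol
Product: 16 (2S)-2-[(2R,5R)-5-[(2R)-but-3-en-2-yl]-2-methyloxolan-2-yl]-2-hydroxyacetaldehyde
Conditions: TEMPO (10 mol %), PhI(OAc)2 (1.1 equiv), CH2Cl2, 0 °C → rt; crude used at once
Reagents that add atoms: none
Why: Oxoammonium (TEMPO) oxidation is selective for the primary hydroxyl over the hindered secondary one next to the quaternary C4, so C3 is untouched (its descriptor changes only through CIP priority).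

Step 10
Reactants: 16 α-hydroxy aldehyde; 4 methyl (2Z)-2-(bromomethyl)-4-(tert-butyldimethylsilyloxy)but-2-enoate
Product: 19 (4S,5S)-4-[(tert-butyldimethylsilyloxy)methyl]-5-[(R)-hydroxy{(2R,5R)-5-[(2R)-but-3-en-2-yl]-2-methyloxolan-2-yl}methyl]-3-methylideneoxolan-2-one, via allylindium reagent 17 (not isolated), via dihydroxy ester 18 (not isolated)
Conditions: indium powder (2 equiv), 4 (1.5 equiv), THF/H2O (1:1), rt; then PPTS (cat.), CH2Cl2, rt
Reagents that add atoms: none
Why: Indium-mediated Barbier allylation in water, where the free α-hydroxyl and the aldehyde oxygen chelate indium (Cram-chelate model) so C2-OH forms syn to C3-OH (C2 S), the (Z)-γ-substituted 2-(alkoxycarbonyl)allyl metal reacts through its γ-carbon in a cyclic transition state to give the syn C1/C2 pair, and lactonisation of the C2 hydroxyl onto the ester places the C14 and C3 substituents cis on the γ-lactone (C1 set).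

Step 11
Reactants: 19 C3-hydroxy α-methylene lactone
Product: 20 C3-O-tert-butyldimethylsilyl ether of 19
Conditions: TBSOTf, 2,6-lutidine, CH2Cl2, −78 → 0 °C
Reagents that add atoms: tert-butyldimethylsilyl triflate, CC(C)(C)[Si](C)(C)OS(=O)(=O)C(F)(F)F
Why: Silyl triflate silylation masks the hindered C3 hydroxyl, which would otherwise lactonise onto C14 once that carbon is oxidised.

Step 12
Reactants: 20 bis-silylated α-methylene lactone
Product: 22 (3R,4S,5S)-3-methyl lactone (C15 methyl trans to the C1 and C2 substituents), via C15-epimer mixture 21 (not isolated)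
Conditions: NaBH4, MeOH/THF, −20 → 0 °C; then DBU (0.3 equiv), toluene, 60 °C
Reagents that add atoms: none
Why: Conjugate (1,4-) hydride reduction of the α-methylene lactone followed by DBU-mediated enolisation and reprotonation puts the C15 methyl on the face opposite the two cis ring substituents (thermodynamic control), setting C15 (R).

Step 13
Reactants: 22 α-methyl lactone with C8 vinyl group; 8 (2E)-3-iodo-2-methylprop-2-en-1-yl pivalate
Product: 24 seco compound carrying the (3E)-4-methyl-5-(pivaloyloxy)pent-3-en-1-yl chain (C9–C13) on C8, via B-alkyl-9-BBN borane 23 (not isolated)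
Conditions: 9-BBN, THF, rt; then 8, Pd(dppf)Cl2 (5 mol %), AsPh3 (10 mol %), K3PO4 (aq), DMF, rt
Reagents that add atoms: none
Why: B-alkyl Suzuki–Miyaura coupling, in which 9-BBN hydroborates only the terminal vinyl group anti-Markovnikov and the alkylborane couples with the iodoalkene with retention, installing the 11E trisubstituted alkene.

Step 14
Reactants: 24 bis-silyl seco pivalate
Product: 25 C14 primary alcohol (C3-OTBS kept)
Conditions: HF·pyridine, pyridine, THF, 0 °C
Reagents that add atoms: none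
Why: Buffered fluoride cleaves the unhindered primary silyl ether much faster than the secondary one flanked by the quaternary C4 (selective desilylation).

Step 15
Reactants: 25 C14 primary alcohol
Product: 27 C14 carboxylic acid, via aldehyde 26 (not isolated)
Conditions: TEMPO (20 mol %), PhI(OAc)2 (2.2 equiv), MeCN/H2O (1:1), rt
Reagents that add atoms: water, O
Why: Oxoammonium oxidation in aqueous acetonitrile takes the primary alcohol through the aldehyde hydrate to the acid under near-neutral conditions that neither epimerise C1 nor touch the alkene or pivalate.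

Step 16
Reactants: 27 C14 carboxylic acid
Product: 28 S-(pyridin-2-yl) C14 thioester
Conditions: 2,2'-dipyridyl disulfide, PPh3, CH2Cl2, rt
Reagents that add atoms: 2,2'-dipyridyl disulfide, c1ccc(nc1)SSc1ccccn1
Why: Mukaiyama redox condensation forms the 2-pyridyl thioester without base, which could epimerise C1 or open the lactone by β-elimination.

Step 17
Reactants: 28 S-(pyridin-2-yl) thioester with (E)-allylic pivalate
Product: 29 C3-O-tert-butyldimethylsilyl ether of the target (14-membered β,γ-unsaturated ketone)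
Conditions: NiBr2(dme) (20 mol %), 4,4'-di-tert-butyl-2,2'-bipyridine (24 mol %), Zn dust (4 equiv), DMA/THF (4:1), 28 added by syringe pump over 12 h (final 2 mM), 25 °C; aq. NH4Cl work-up
Reagents that add atoms: none
Why: Proposed new method: zerovalent nickel (formed from NiBr2(dme) and Zn) inserts into the N-chelation-activated C(acyl)–S bond of the 2-pyridyl thioester, Zn reduces the divalent acylnickel to a monovalent acylnickel that ionises the tethered allylic pivalate (or an allylnickel formed first captures the thioester), and the trivalent acyl(allyl)nickel reductively eliminates at the unsubstituted allyl terminus C13, closing the 14-membered ring by the C13–C14 bond as the β,γ-unsaturated ketone with the 11E geometry kept and without base, so C1 and the β-acyloxy ketone survive, while slow addition at 2 mM favours ring closure over dimerisation; the closest known reaction type is the intermolecular nickel-catalysed reductive cross-electrophile ketone synthesis (2-pyridyl thioester or acid chloride plus alkyl halide, Zn or Mn) together with nickel-catalysed reductive couplings of allylic esters, which have not been merged into an acyl–allyl macrocyclisation.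

Step 18
Reactants: 29 C3 silyl ether of the target
Product: 30 target CNP0386136.3
Conditions: 48% aq. HF, MeCN, 0 °C → rt
Reagents that add atoms: none
Why: Acidic fluoride desilylation frees the C3 hydroxyl without base, which would cause β-elimination of the lactone oxygen or conjugation of the β,γ-enone.

**Compound list**
1 | methyl acrylate | C=CC(=O)OC | starting material
2 | (tert-butyldimethylsilyloxy)acetaldehyde | O=CCO[Si](C)(C)C(C)(C)C | starting material
3 | methyl 2-[2-(tert-butyldimethylsilyloxy)-1-hydroxyethyl]prop-2-enoate (racemic) | C=C(C(=O)OC)C(O)CO[Si](C)(C)C(C)(C)C | intermediate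
4 | methyl (2Z)-2-(bromomethyl)-4-(tert-butyldimethylsilyloxy)but-2-enoate | COC(=O)/C(CBr)=C/CO[Si](C)(C)C(C)(C)C | intermediate
5 | prop-2-yn-1-ol | C#CCO | starting material
6 | alkenylalane: (E)-1-(dimethylalumanyl)-2-methyl-3-(dimethylalumanyloxy)prop-1-ene (CH3 and Al cis) | C/C(CO[Al](C)C)=C\[Al](C)C | intermediate
7 | (2E)-3-iodo-2-methylprop-2-en-1-ol | C/C(CO)=C\I | intermediate
8 | (2E)-3-iodo-2-methylprop-2-en-1-yl pivalate | C/C(COC(=O)C(C)(C)C)=C\I | intermediate
9 | neryl acetate, (2Z)-3,7-dimethylocta-2,6-dien-1-yl acetate | CC(C)=CCC/C(C)=C\COC(C)=O | starting material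
10 | (2Z)-5-(3,3-dimethyloxiran-2-yl)-3-methylpent-2-en-1-yl acetate (racemic epoxide) | CC1(C)OC1CC/C(C)=C\COC(C)=O | intermediate
11 | (2Z)-3-methyl-6-oxohex-2-en-1-yl acetate | O=CCC/C(C)=C\COC(C)=O | intermediate
12 | (2Z,6R,7R)-1-acetoxy-3,7-dimethylnona-2,8-dien-6-yl diisopinocampheylborinate | C=C[C@@H](C)[C@H](OB([C@@H]1C[C@@H]2C[C@H]([C@H]1C)C2(C)C)[C@@H]1C[C@@H]2C[C@H]([C@H]1C)C2(C)C)CC/C(C)=C\COC(C)=O | intermediate
13 | (2Z,6R,7R)-3,7-dimethylnona-2,8-diene-1,6-diol | C=C[C@@H](C)[C@H](O)CC/C(C)=C\CO | intermediate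
14 | [(2R,3S)-3-[(3R,4R)-3-hydroxy-4-methylhex-5-en-1-yl]-3-methyloxiran-2-yl]methanol | C=C[C@@H](C)[C@H](O)CC[C@]1(C)O[C@@H]1CO | intermediate
15 | (1R)-1-[(2R,5R)-5-[(2R)-but-3-en-2-yl]-2-methyloxolan-2-yl]ethane-1,2-diol | C=C[C@@H](C)[C@H]1CC[C@@](C)(O1)[C@H](O)CO | intermediate
16 | (2S)-2-[(2R,5R)-5-[(2R)-but-3-en-2-yl]-2-methyloxolan-2-yl]-2-hydroxyacetaldehyde | C=C[C@@H](C)[C@H]1CC[C@@](C)(O1)[C@H](O)C=O | intermediate
17 | [(2Z)-4-(tert-butyldimethylsilyloxy)-2-(methoxycarbonyl)but-2-en-1-yl]indium dibromide | COC(=O)/C(C[In](Br)Br)=C/CO[Si](C)(C)C(C)(C)C | intermediate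
18 | methyl (3S,4S,5R)-5-[(2R,5R)-5-[(2R)-but-3-en-2-yl]-2-methyloxolan-2-yl]-3-[(tert-butyldimethylsilyloxy)methyl]-4,5-dihydroxy-2-methylidenepentanoate | C=C[C@@H](C)[C@H]1CC[C@@](C)(O1)[C@H](O)[C@@H](O)[C@H](CO[Si](C)(C)C(C)(C)C)C(=C)C(=O)OC | intermediate
19 | (4S,5S)-4-[(tert-butyldimethylsilyloxy)methyl]-5-[(R)-hydroxy{(2R,5R)-5-[(2R)-but-3-en-2-yl]-2-methyloxolan-2-yl}methyl]-3-methylideneoxolan-2-one (ring substituents cis) | C=C[C@@H](C)[C@H]1CC[C@@](C)(O1)[C@H](O)[C@H]2OC(=O)C(=C)[C@H]2CO[Si](C)(C)C(C)(C)C | intermediate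
20 | C3-O-tert-butyldimethylsilyl ether of 19 | C=C[C@@H](C)[C@H]1CC[C@@](C)(O1)[C@H](O[Si](C)(C)C(C)(C)C)[C@H]2OC(=O)C(=C)[C@H]2CO[Si](C)(C)C(C)(C)C | intermediate
21 | 3-methyloxolan-2-one from 20, both C15 epimers | C=C[C@@H](C)[C@H]1CC[C@@](C)(O1)[C@H](O[Si](C)(C)C(C)(C)C)[C@H]2OC(=O)C(C)[C@H]2CO[Si](C)(C)C(C)(C)C | intermediate
22 | (3R,4S,5S)-3-methyl lactone: C15 methyl trans to the cis pair CH2OTBS (C1) and C3 side chain (C2); C3-OTBS; C8 vinyl | C=C[C@@H](C)[C@H]1CC[C@@](C)(O1)[C@H](O[Si](C)(C)C(C)(C)C)[C@H]2OC(=O)[C@H](C)[C@H]2CO[Si](C)(C)C(C)(C)C | intermediate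
23 | B-alkyl-9-borabicyclo[3.3.1]nonane from 22 (boron on C10) | B1(CC[C@@H](C)[C@H]2CC[C@@](C)(O2)[C@H](O[Si](C)(C)C(C)(C)C)[C@H]3OC(=O)[C@H](C)[C@H]3CO[Si](C)(C)C(C)(C)C)C4CCCC1CCC4 | intermediate
24 | seco pivalate: 22 with the C8 vinyl replaced by the (3E)-4-methyl-5-(pivaloyloxy)pent-3-en-1-yl chain | C/C(COC(=O)C(C)(C)C)=C\CC[C@@H](C)[C@H]1CC[C@@](C)(O1)[C@H](O[Si](C)(C)C(C)(C)C)[C@H]2OC(=O)[C@H](C)[C@H]2CO[Si](C)(C)C(C)(C)C | intermediate
25 | C14 primary alcohol of 24 (C3-OTBS kept) | C/C(COC(=O)C(C)(C)C)=C\CC[C@@H](C)[C@H]1CC[C@@](C)(O1)[C@H](O[Si](C)(C)C(C)(C)C)[C@H]2OC(=O)[C@H](C)[C@H]2CO | intermediate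
26 | C14 aldehyde | C/C(COC(=O)C(C)(C)C)=C\CC[C@@H](C)[C@H]1CC[C@@](C)(O1)[C@H](O[Si](C)(C)C(C)(C)C)[C@H]2OC(=O)[C@H](C)[C@H]2C=O | intermediate
27 | C14 carboxylic acid | C/C(COC(=O)C(C)(C)C)=C\CC[C@@H](C)[C@H]1CC[C@@](C)(O1)[C@H](O[Si](C)(C)C(C)(C)C)[C@H]2OC(=O)[C@H](C)[C@H]2C(O)=O | intermediate
28 | S-(pyridin-2-yl) C14 thioester | C/C(COC(=O)C(C)(C)C)=C\CC[C@@H](C)[C@H]1CC[C@@](C)(O1)[C@H](O[Si](C)(C)C(C)(C)C)[C@H]2OC(=O)[C@H](C)[C@H]2C(=O)Sc1ccccn1 | intermediate
29 | C3-O-tert-butyldimethylsilyl ether of the target | C/C1=C\CC[C@@H](C)[C@H]2CC[C@@](C)(O2)[C@H](O[Si](C)(C)C(C)(C)C)[C@H]2OC(=O)[C@H](C)[C@H]2C(=O)C1 | intermediate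
30 | CNP0386136.3, (1R,2S,3R,4R,7R,8R,15R,11E)-3-hydroxy-14-oxo-4,7-epoxycembr-11-en-16,2-olide | C/C1=C\CC[C@@H](C)[C@H]2CC[C@@](C)(O2)[C@H](O)[C@H]2OC(=O)[C@H](C)[C@H]2C(=O)C1 | target

**Count and risks**
Total steps: 18 (fragment A: 2, fragment B: 2, main line: 14). Longest linear sequence: 14 steps (steps 5–18, from neryl acetate 9).

Step 17 (the proposed new macrocyclisation) may fail through oligomerisation, coupling at the internal allyl terminus, E/Z erosion in the allylnickel, or decarbonylation. The fallback is a B-alkyl Suzuki macrocyclisation, which is known chemistry. It sets out from 22. HF·pyridine removes the primary silyl group to give the primary alcohol F1. Dess–Martin oxidation gives the aldehyde F2. Zinc-mediated Barbier propargylation (propargyl bromide, Zn dust, THF/aq. NH4Cl) gives the homopropargylic alcohol F3 as both C14 epimers. Negishi carboalumination and iodinolysis (AlMe3, Cp2ZrCl2, then I2) give the (E)-iodoalkene F4. Hydroboration of the C8 vinyl group with 9-BBN and intramolecular coupling at 1 mM (Pd(dppf)Cl2, AsPh3, Cs2CO3, DMF/THF/H2O) close the ring at C10–C11 to the macrocyclic alcohol F5. Dess–Martin oxidation comes back to the route at 29.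

Step 10 sets C1 and C2 in one operation and depends on chelation by the free hydroxyl and on the syn preference of the (Z)-allyl metal; it may also suffer 1,4-elimination of the silyloxy group. The fallback enforces the cis C1/C2 relationship with a tether and sets out from 16. Vinylmagnesium bromide (CH2=CHMgBr, excess, THF, −78 °C, magnesium alkoxide chelate) gives the syn diol F6. Acylation of the less hindered allylic C2 hydroxyl with methacryloyl chloride gives the methacrylate F7. Ring-closing metathesis (second-generation Grubbs catalyst, RuCl2(=CHPh)(PCy3)(H2IMes), dilute CH2Cl2) gives the α-methylbutenolide F8. Silylation of C3-OH with (bromomethyl)chlorodimethylsilane gives the bromomethylsilyl ether F9. Silicon-tethered 6-exo radical cyclisation onto C1 (Bu3SnH, AIBN, benzene, 80 °C), then DBU, gives the cis-fused bicyclic siloxane F10 with the C15 methyl trans. Tamao oxidation (KF, KHCO3, H2O2) gives the diol F11, and TBSOTf/2,6-lutidine comes back to the route at 22.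

Step 9 may give glycol cleavage by PhI(OAc)2 or loss of the labile α-hydroxy aldehyde by dimerisation. The fallback sets out from 15. TESCl/imidazole gives the bis(triethylsilyl) ether F12. Swern oxidation, which cleaves and oxidises only the primary triethylsilyl ether, gives the α-(triethylsilyloxy) aldehyde F13. HF·pyridine in THF at 0 °C releases the hydroxyl and comes back to the route at 16.

**Further compounds**
F1 | step 17 | C14 primary alcohol from 22 (C3-OTBS and C8 vinyl kept) | C=C[C@@H](C)[C@H]1CC[C@@](C)(O1)[C@H](O[Si](C)(C)C(C)(C)C)[C@H]2OC(=O)[C@H](C)[C@H]2CO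
F2 | step 17 | C14 aldehyde of F1 | C=C[C@@H](C)[C@H]1CC[C@@](C)(O1)[C@H](O[Si](C)(C)C(C)(C)C)[C@H]2OC(=O)[C@H](C)[C@H]2C=O
F3 | step 17 | homopropargylic alcohol (C14 carbinol, both epimers) | C=C[C@@H](C)[C@H]1CC[C@@](C)(O1)[C@H](O[Si](C)(C)C(C)(C)C)[C@H]2OC(=O)[C@H](C)[C@H]2C(O)CC#C
F4 | step 17 | (E)-iodoalkene: C14 carbinol bearing CH2–C(CH3)=CH–I | C=C[C@@H](C)[C@H]1CC[C@@](C)(O1)[C@H](O[Si](C)(C)C(C)(C)C)[C@H]2OC(=O)[C@H](C)[C@H]2C(O)C/C(C)=C/I
F5 | step 17 | macrocyclic C14 alcohol (29 with CH(OH) at C14, both epimers) | C/C1=C\CC[C@@H](C)[C@H]2CC[C@@](C)(O2)[C@H](O[Si](C)(C)C(C)(C)C)[C@H]2OC(=O)[C@H](C)[C@H]2C(O)C1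
F6 | step 10 | syn diol from vinyl addition (C2 carbinol bearing vinyl, C3-OH) | C=C[C@@H](C)[C@H]1CC[C@@](C)(O1)[C@H](O)[C@@H](O)C=C
F7 | step 10 | C2-O-methacrylate of F6 | C=C[C@@H](C)[C@H]1CC[C@@](C)(O1)[C@H](O)[C@@H](OC(=O)C(C)=C)C=C
F8 | step 10 | α-methylbutenolide (C1=C15 alkene, C3-OH) | C=C[C@@H](C)[C@H]1CC[C@@](C)(O1)[C@H](O)[C@H]2OC(=O)C(C)=C2
F9 | step 10 | C3-O-(bromomethyl)dimethylsilyl ether of F8 | C=C[C@@H](C)[C@H]1CC[C@@](C)(O1)[C@H](O[Si](C)(C)CBr)[C@H]2OC(=O)C(C)=C2
F10 | step 10 | cis-fused bicyclic siloxane (C3–O–Si(CH3)2–C14H2–C1, C15 methyl trans) | C=C[C@@H](C)[C@H]1CC[C@@](C)(O1)[C@H](O3)[C@H]2OC(=O)[C@H](C)[C@H]2C[Si]3(C)C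
F11 | step 10 | diol (C14-OH and C3-OH; 22 without silyl groups) | C=C[C@@H](C)[C@H]1CC[C@@](C)(O1)[C@H](O)[C@H]2OC(=O)[C@H](C)[C@H]2CO
F12 | step 9 | bis(triethylsilyl) ether of 15 | C=C[C@@H](C)[C@H]1CC[C@@](C)(O1)[C@H](O[Si](CC)(CC)CC)CO[Si](CC)(CC)CC
F13 | step 9 | α-(triethylsilyloxy) aldehyde (C2 aldehyde, C3-OTES) | C=C[C@@H](C)[C@H]1CC[C@@](C)(O1)[C@H](O[Si](CC)(CC)CC)C=O
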